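Assumption: 2-(oxetan-3-yl)acetaldehyde and both antipodes of the two organocatalysts are taken as catalogue items; operations run in one flask without isolation count as one step. C1–C4 below are the four sp3 ring carbons of the target tetralin (C1 carries the aryl group).

**Retrosynthetic overview**
1. Tetralin ring B ⇐ acid-triggered 1,2-shift of the benzylic C1 (dienone–phenol ring expansion, five- to six-membered) in a spiro[4.5]deca-6,9-dien-8-one.
2. Spiro-cyclopentane ⇐ phenolate para (ipso) alkylation by CH2Br in a gem-bis(guaiacyl) bromide. Ring order: arenes (from catechol) → cyclopentane → cyclohexane.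
3. CH2Br and the C3 stereocentre ⇐ desymmetrising bromide opening of an oxetane.
4. C1–C2 bond and the C2 stereocentre ⇐ amine-catalysed 1,6-addition of 2-(oxetan-3-yl)acetaldehyde to the quinone methide of bisguaiacol F.
5. Bisguaiacol F ⇐ 2 guaiacol + CH2O; guaiacol ⇐ catechol + MeI.

**Route**

Step 1
Reactants: 1 catechol
Product: 2 guaiacol (2-methoxyphenol)
Conditions: MeI (1.0 equiv), K2CO3 (1.0 equiv), acetone, reflux; catechol in 1.5-fold excess, recovered
Reagents that add atoms: iodomethane, CI
Why: Williamson mono-O-methylation with limiting MeI, in which the mono-phenolate is the reacting nucleophile and over-methylation is held back by the excess catechol; no stereocentre.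

Step 2
Reactants: 2 guaiacol (2 equiv consumed, 6 equiv charged), 3 formaldehyde
Product: 4 4,4'-methylenebis(2-methoxyphenol) (bisguaiacol F)
Conditions: 37% aq HCHO, Amberlyst-15, 70 °C; p,p'-isomer crystallised from toluene/heptane
Reagents that add atoms: none
Why: acid-catalysed hydroxymethylation/Friedel–Crafts condensation (Baeyer bisphenol synthesis) in which the free OH directs both C–C bonds para and the excess guaiacol stops the reaction at the dimer; no stereocentre.

Step 3
Reactants: 4 bisguaiacol F, 5 2-(oxetan-3-yl)acetaldehyde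
Product: 8 (2R)-3,3-bis(4-hydroxy-3-methoxyphenyl)-2-(oxetan-3-yl)propan-1-ol, via quinone methide 6 (not isolated), via aldehyde 7 (not isolated)
Conditions: DDQ (1.0 equiv), 4 Å MS, CH2Cl2, 0 °C, filter; then 5 (1.5 equiv), (R)-α,α-diphenylprolinol TMS ether (10 mol%), PhCO2H (20 mol%), −20 °C; then NaBH4, MeOH, 0 °C
Reagents that add atoms: none
Why: Proposed new method: DDQ abstracts hydride from the doubly benzylic CH2 of 4 to give the unhindered phenolic p-quinone methide 6 (kept neutral and H-bond-activated by the acid additive), and the E-enamine of 5 with the (R)-prolinol ether, one face shielded by the CPh2OTMS group, adds 1,6 to its methine carbon to form the C1–C2 bond and set C2 as R (C1 is not stereogenic because both aryl groups are identical; the α-branched product no longer forms an enamine and is reduced in situ); the closest known reaction types are the diarylprolinol-ether-catalysed 1,6-addition of aldehydes to 2,6-di-tert-butyl p-quinone methides and the DDQ-mediated oxidative α-alkylation of aldehydes with diarylmethanes, neither shown for a tert-butyl-free bis-phenolic quinone methide made in the flask.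

Step 4
Reactants: 8 (2R)-3,3-bis(4-hydroxy-3-methoxyphenyl)-2-(oxetan-3-yl)propan-1-ol
Product: 10 (2R,3R)-2-{bis[3-methoxy-4-(trimethylsilyloxy)phenyl]methyl}-3-(bromomethyl)-1,4-bis(trimethylsilyloxy)butane, via silyl ether 9 (not isolated)
Conditions: HMDS (2 equiv), saccharin (1 mol%), CH2Cl2, 40 °C, evaporate; then TMSBr (1.2 equiv), chiral aryl-pyrrolidine squaramide H-bond-donor catalyst (5 mol%, the antipode that attacks the pro-R CH2), TBME, −78 to −40 °C; evaporate, filter through dry Celite, use crude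
Reagents that add atoms: hexamethyldisilazane, C[Si](C)(C)N[Si](C)(C)C; bromotrimethylsilane, C[Si](C)(C)Br
Why: per-silylation (no free OH, hence no HBr background) followed by the known squaramide-catalysed enantioselective oxetane opening with TMSBr, used here as a catalyst-controlled diastereoselective desymmetrisation in which the catalyst-bound bromide attacks the pro-R CH2 of the silyl-activated oxetane by SN2 and sets C3 as R while C2 is untouched.

Step 5
Reactants: 10 (2R,3R)-2-{bis[3-methoxy-4-(trimethylsilyloxy)phenyl]methyl}-3-(bromomethyl)-1,4-bis(trimethylsilyloxy)butane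
Product: 13 (+)-isolariciresinol, via bisphenolate 11 (not isolated), via spirodienone 12 (not isolated)
Conditions: t-BuOK (2.0 equiv), THF/t-BuOH, 0 to 45 °C; then 2 M aq HCl, THF, 45 °C
Reagents that add atoms: none
Why: tert-butoxide unmasks the two phenolates and one of them alkylates C4 through its para carbon (Winstein Ar1-5 alkylative dearomatisation, the only carbon nucleophile that can reach the bromide, with the other aryl placed trans to the C2 substituent) to give the spiro-cyclopentane dienone, after which acid triggers the dienone–phenol rearrangement in which the p-hydroxybenzylic C1 shifts 1,2 from the spiro carbon to the neighbouring CH remote from OMe (the more electron-poor β-carbon), expanding the five-membered ring to the aromatised tetralin with OH para to C4a and OMe para to C8a and C1 trans to C2 (the cation-like migrating carbon lets any C1 epimer converge), while the alkyl silyl ethers are hydrolysed.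

**Compound list**
1 | catechol (benzene-1,2-diol) | Oc1ccccc1O | starting material
2 | guaiacol (2-methoxyphenol) | COc1ccccc1O | intermediate
3 | formaldehyde | C=O | starting material
4 | 4,4'-methylenebis(2-methoxyphenol) (bisguaiacol F) | COc1cc(Cc2ccc(O)c(OC)c2)ccc1O | intermediate
5 | 2-(oxetan-3-yl)acetaldehyde | O=CCC1COC1 | starting material
6 | 4-[(4-hydroxy-3-methoxyphenyl)methylidene]-2-methoxycyclohexa-2,5-dien-1-one (p-quinone methide of 4) | COC1=CC(=Cc2ccc(O)c(OC)c2)C=CC1=O | intermediate
7 | (2R)-3,3-bis(4-hydroxy-3-methoxyphenyl)-2-(oxetan-3-yl)propanal | C1OCC1[C@@H](C(c2ccc(O)c(OC)c2)c2ccc(O)c(OC)c2)C=O | intermediate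
8 | (2R)-3,3-bis(4-hydroxy-3-methoxyphenyl)-2-(oxetan-3-yl)propan-1-ol | C1OCC1[C@@H](C(c2ccc(O)c(OC)c2)c2ccc(O)c(OC)c2)CO | intermediate
9 | tris(trimethylsilyl) ether of 8 (2R) | C1OCC1[C@@H](C(c2ccc(O[Si](C)(C)C)c(OC)c2)c2ccc(O[Si](C)(C)C)c(OC)c2)CO[Si](C)(C)C | intermediate
10 | (2R,3R)-2-{bis[3-methoxy-4-(trimethylsilyloxy)phenyl]methyl}-3-(bromomethyl)-1,4-bis(trimethylsilyloxy)butane | BrC[C@@H](CO[Si](C)(C)C)[C@@H](C(c1ccc(O[Si](C)(C)C)c(OC)c1)c1ccc(O[Si](C)(C)C)c(OC)c1)CO[Si](C)(C)C | intermediate
11 | dipotassium bis-phenolate of 10 (aryl silyl groups removed; 2R,3R) | BrC[C@@H](CO[Si](C)(C)C)[C@@H](C(c1ccc([O-])c(OC)c1)c1ccc([O-])c(OC)c1)CO[Si](C)(C)C.[K+].[K+] | intermediate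
12 | (1S,2R,3R)-1-(4-hydroxy-3-methoxyphenyl)-7-methoxy-2,3-bis[(trimethylsilyloxy)methyl]spiro[4.5]deca-6,9-dien-8-one, potassium phenolate, both epimers at the spiro carbon | COc1cc([C@H]2C3(C=CC(=O)C(OC)=C3)C[C@@H](CO[Si](C)(C)C)[C@@H]2CO[Si](C)(C)C)ccc1[O-].[K+] | intermediate
13 | (+)-isolariciresinol, (1S,2R,3R)-7-hydroxy-1-(4-hydroxy-3-methoxyphenyl)-6-methoxy-1,2,3,4-tetrahydronaphthalene-2,3-dimethanol | COc1cc([C@H]2c3cc(O)c(OC)cc3C[C@@H](CO)[C@@H]2CO)ccc1O | target

**Totals**
Total steps: 5. Longest linear sequence: 5 (1 → 2 → 4 → 8 → 10 → 13).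

**Steps most likely to fail, with fallbacks**

Step 3 (the proposed new step). The unhindered quinone methide may oligomerise or be deprotonated to an unreactive dye anion, or the ee may be low. The fallback uses known chemistry, an Enders SAMP-hydrazone alkylation; it sets out from 4 (and uses 5) and comes back to the route at 8. Compound 4 is silylated (TBSCl, imidazole, DMF) to 4,4'-methylenebis[1-(tert-butyldimethylsilyloxy)-2-methoxybenzene] F1. This is brominated at the doubly benzylic CH2 (NBS, AIBN, PhCF3, 80 °C) to bromobis[4-(tert-butyldimethylsilyloxy)-3-methoxyphenyl]methane F2, used crude. Aldehyde 5 is condensed with SAMP to the SAMP hydrazone of 5 F3. Deprotonation (LDA, THF, −78 °C) and alkylation with F2 give the (2R)-alkylated SAMP hydrazone F4; SAMP gives the R centre here by the usual Enders model. Mild hydrazone cleavage (aq CuCl2, THF) gives (2R)-3,3-bis[4-(tert-butyldimethylsilyloxy)-3-methoxyphenyl]-2-(oxetan-3-yl)propanal F5. NaBH4 gives the corresponding propan-1-ol F6, and TBAF removes the silyl groups to give 8.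

Step 4. A pendant silyl ether or an aryl ring may compete with bromide for the activated oxetane, or the catalyst may be mismatched with C2. The fallback replaces catalyst control by thermodynamic control; it sets out from 7 (isolated in step 3 by leaving out the borohydride) and comes back at 10. Pinnick oxidation (NaClO2, NaH2PO4, 2-methyl-2-butene, t-BuOH/H2O) gives (2R)-3,3-bis(4-hydroxy-3-methoxyphenyl)-2-(oxetan-3-yl)propanoic acid F7. With CSA in CH2Cl2 the acid opens the oxetane (5-exo) and the hydroxy-lactone equilibrates by transesterification to the trans isomer, (3R,4S)-3-[bis(4-hydroxy-3-methoxyphenyl)methyl]-4-(hydroxymethyl)oxolan-2-one F8, so the arm that stays free is chosen by thermodynamics. An Appel reaction (CBr4, PPh3) gives (3R,4R)-3-[bis(4-hydroxy-3-methoxyphenyl)methyl]-4-(bromomethyl)oxolan-2-one F9. DIBAL-H (toluene/CH2Cl2, −78 to 0 °C) gives (2R,3R)-2-[bis(4-hydroxy-3-methoxyphenyl)methyl]-3-(bromomethyl)butane-1,4-diol F10, and HMDS silylation gives 10.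

Step 5 (the ring-expansion step). Unmasking phenolates from silyl ethers in the presence of a β-branched bromide may be messy, and a one-pot sequence gives no chance to purify the spirodienone. The fallback changes the protecting-group strategy and runs the two stages separately; it sets out from 10 and comes back at 13. Methanolysis (cat. K2CO3, MeOH, 0 °C) gives the bromo-diol F10, which is locked as the acetonide (2,2-dimethoxypropane, PPTS), (5R,6R)-5-[bis(4-hydroxy-3-methoxyphenyl)methyl]-6-(bromomethyl)-2,2-dimethyl-1,3-dioxepane F11. Classical t-BuOK/t-BuOH at 50 °C gives the isolable acetonide of the spirodienone diol F12. Treatment with 2 M HCl/THF at 45 °C cleaves the acetal and effects the ring expansion to 13.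

**Further compounds**
F1 | step 3 | 4,4'-methylenebis[1-(tert-butyldimethylsilyloxy)-2-methoxybenzene] | COc1cc(Cc2ccc(O[Si](C)(C)C(C)(C)C)c(OC)c2)ccc1O[Si](C)(C)C(C)(C)C
F2 | step 3 | bromobis[4-(tert-butyldimethylsilyloxy)-3-methoxyphenyl]methane | COc1cc(C(Br)c2ccc(O[Si](C)(C)C(C)(C)C)c(OC)c2)ccc1O[Si](C)(C)C(C)(C)C
F3 | step 3 | SAMP hydrazone of 5, (E)-N-[(2S)-2-(methoxymethyl)pyrrolidin-1-yl]-2-(oxetan-3-yl)ethan-1-imine | COC[C@@H]1CCCN1/N=C/CC1COC1
F4 | step 3 | (2R)-alkylated SAMP hydrazone, (E)-N-[(2S)-2-(methoxymethyl)pyrrolidin-1-yl]-(2R)-3,3-bis[4-(tert-butyldimethylsilyloxy)-3-methoxyphenyl]-2-(oxetan-3-yl)propan-1-imine | COC[C@@H]1CCCN1/N=C/[C@@H](C1COC1)C(c1ccc(O[Si](C)(C)C(C)(C)C)c(OC)c1)c1ccc(O[Si](C)(C)C(C)(C)C)c(OC)c1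
F5 | step 3 | (2R)-3,3-bis[4-(tert-butyldimethylsilyloxy)-3-methoxyphenyl]-2-(oxetan-3-yl)propanal | C1OCC1[C@@H](C(c2ccc(O[Si](C)(C)C(C)(C)C)c(OC)c2)c2ccc(O[Si](C)(C)C(C)(C)C)c(OC)c2)C=O
F6 | step 3 | (2R)-3,3-bis[4-(tert-butyldimethylsilyloxy)-3-methoxyphenyl]-2-(oxetan-3-yl)propan-1-ol | C1OCC1[C@@H](C(c2ccc(O[Si](C)(C)C(C)(C)C)c(OC)c2)c2ccc(O[Si](C)(C)C(C)(C)C)c(OC)c2)CO
F7 | step 4 | (2R)-3,3-bis(4-hydroxy-3-methoxyphenyl)-2-(oxetan-3-yl)propanoic acid | C1OCC1[C@@H](C(c2ccc(O)c(OC)c2)c2ccc(O)c(OC)c2)C(=O)O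
F8 | step 4 | (3R,4S)-3-[bis(4-hydroxy-3-methoxyphenyl)methyl]-4-(hydroxymethyl)oxolan-2-one | OC[C@H]1COC(=O)[C@@H]1C(c2ccc(O)c(OC)c2)c2ccc(O)c(OC)c2
F9 | step 4 | (3R,4R)-3-[bis(4-hydroxy-3-methoxyphenyl)methyl]-4-(bromomethyl)oxolan-2-one | BrC[C@H]1COC(=O)[C@@H]1C(c2ccc(O)c(OC)c2)c2ccc(O)c(OC)c2
F10 | step 4 | (2R,3R)-2-[bis(4-hydroxy-3-methoxyphenyl)methyl]-3-(bromomethyl)butane-1,4-diol | BrC[C@@H](CO)[C@@H](C(c1ccc(O)c(OC)c1)c1ccc(O)c(OC)c1)CO
F11 | step 5 | (5R,6R)-5-[bis(4-hydroxy-3-methoxyphenyl)methyl]-6-(bromomethyl)-2,2-dimethyl-1,3-dioxepane | BrC[C@H]1COC(C)(C)OC[C@@H]1C(c2ccc(O)c(OC)c2)c2ccc(O)c(OC)c2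
F12 | step 5 | acetonide of the spirodienone diol (1S,2R,3R; both epimers at the spiro carbon) | COc1cc([C@H]2C3(C=CC(=O)C(OC)=C3)C[C@H]4COC(C)(C)OC[C@H]24)ccc1O
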